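(The readings were computed for an exercise; noise was put on by code.)

G is the substrate: it turns into D, J carries D on to Q, and E competes for D to give L. E may also slip into X or attack Q to give Z.

| flask | G | J | E | remark | time |
|---|---|---|---|---|---|
| Friday's | 0.50 M | 0.50 M | 0.65 M (fed, over 1.0 h) | run made earlier |  |
| Tuesday's | 0.50 M | 1.1 M | 0.65 M (fed, over 1.0 h) | run made earlier |  |
| flask | 0.50 M | 0.750 M | 0.650 M (fed, over 1.0 h) |  | 3.0 h |

| Friday's: time / h | Friday's: Q / % | Tuesday's: time / h | Tuesday's: Q / % |
|---|---|---|---|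
| 0.200 | 8 | 0.667 | 26 |
| 0.417 | 17 | 1.33 | 37 |
| 1.00 | 26 | 2.00 | 49 |
| 2.50 | 37 | 2.50 | 50 |

(readings scatter by 1.5 percentage points)

- amount of Q in percent of the G charged, at 20 min, 1.0 h and 3.0 h

Climb the time scales from fast to slow. D comes first: Friday's flask shows 8% Q at 0.200 h, with no lag visible, so you can treat D as caught soon after it forms.

G comes next. Friday's flask makes Q at 0.408 h⁻¹ of the G charged, and Tuesday's flask, with twice the J, makes it at 0.390 h⁻¹. So G → D looks like the rate-limiting step.

The feed takes 1.0 h, and Friday's flask still gains Q after it, with 37% at 2.50 h against 26% at 1.00 h, so I expect G to be still turning into D once the whole charge of E is in. Later D then faces both rivals. Take the symmetric case as the zero of the scale, a selectivity factor of one, and define the even share: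

s = J charged / (J charged + E charged)

Friday's flask: 43.5%; Tuesday's flask: 62.9%; new flask: 53.6%

The readings at 2.50 h give Q/s:

Friday's flask: 85.1%; Tuesday's flask: 79.5%; mean w = 82.3%

My reckoning for the new flask uses w, s and the early pace:

20 min: 13.6%
1.0 h: 28.9%, placed by s between Friday's reading and Tuesday's interpolated one
3.0 h: 44.1%

The last line is a 2.50 h value carried to 3.0 h, so I take it as a low estimate: the step in Tuesday's flask from 49% to 50% lies within a scatter of 1.5 percentage points and shows no plateau.

The forecast gives 14%, 29% and 44%, by a different route: “I interpolate, weighting slightly toward the low-J run”.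

The new flask gives 15.6%, 31.2% and 46.3%.

    E + Q → Z (k = 7.70 × 10⁻⁵ M⁻¹ s⁻¹)
    E ⇌ X (K = 1.40, k = 1.80 × 10⁻⁴ s⁻¹)
    E + D → L (k = 0.0190 M⁻¹ s⁻¹)
    J + D → Q (k = 0.0120 M⁻¹ s⁻¹)
    G → D (k = 1.90 × 10⁻⁴ s⁻¹)

At 3.00 h in the new flask, J uses D 1.6 times as fast as E does. Q/s there is 86.4%. Put on Friday's s, that yields 37.6%, against the 37% read at 2.50 h.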